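## The problem

Compound 44 is a germacranolide; germacrane numbering is used throughout (ring C1–C10, butenolide C7=C11–C12(=O)–O–C6, C13 on C11, C14 on C10, C15 on C4). A ten-membered carbocycle is fused across C6–C7 to the butenolide and holds the C1(10) double bond with both ring bonds cis, a trans C2–C3 oxirane, and a C4–C5 oxirane in which C3 and C6 are cis. Seven ring stereocentres (2R,3S,4S,5S,6R,8R,9R) and the 2S centre of the C9 2-methyloxirane-2-carboxylate have to be set. C2 and C3 have no neighbouring directing group once C1 is sp2 and so need reagent control at an earlier oxidation state. The C6 carbinol can direct the C4–C5 epoxidation (threo relation) and later fixes the face on which C8 is attacked, so C4, C5, C8 and C9 can all be derived from C6. Four different esters (acetates at C8 and C13, 3-methylbut-2-enoate at C14, epoxy ester at C9) sit on four hydroxyls, two of them vicinal. The allylic C2–C3 oxirane (acid ionization; SN2' opening by cuprates, hydrides and zerovalent palladium), the trisubstituted oxirane, the allylic C14 ester and the base-labile butenolide C6–H (a furanolate there would expel the neighbouring oxirane) rule out strong acid, strong nucleophiles and late reductions. The feature that invites a ring-closing aldol is that C8 is the vinylogous gamma position of the C12 carbonyl through C7=C11 and carries an acetate, while C9 carries the other secondary ester: an enol acetate at C8 and an aldehyde at C9 would give the C8–C9 bond, the ring, both centres and the ester differentiation at once.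

## Retrosynthesis

**Ester endgame.** The acetyl C–O bond at C13 and the acyl C–O bond of the C9 epoxy ester are cut. This leads through alcohol 43 and silyl ether 42 to macrocyclic alcohol 39 and acid 41 (from commercial ester 40). Late epoxidation of a C9 methacrylate would give both side-chain epimers, and a C13 acetate carried through the ring closure would be an allylic leaving group on an electron-rich ketene acetal. Compound 39 has one free hydroxyl (C9) and one silyl ether (C13), so each ester goes on without a selectivity problem. The forward steps must acylate a hindered allylic alcohol next to an acetate without acyl migration and remove a primary silyl group beside three oxiranes.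

**C8–C9 ring closure.** In 39 the C8–C9 bond is cut, giving ketene silyl acetal 38 with a Z enol acetate at C7=C8 and an enal at C9. Cuts at C9–C10 or C7–C8 would need vinyl or acyl anion chemistry at hindered carbons, and cuts at C1–C2 or C5–C6 would form sp3–sp3 bonds beside oxiranes. C8–C9 is the only ring bond flanked by a latent aldehyde and a latent vinylogous enolate. The cut removes the ring and two stereocentres and turns the C8/C9 ester problem into "enol acetate versus aldehyde". The forward reaction must be gamma-selective, face-selective at both carbons, and run at high dilution under a Lewis acid that spares the oxiranes.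

**Dienolate precursor.** Compound 38 is traced to lactone aldehyde 33 by functional-group changes only: O–Si (38 to enal 37), C9 oxidation and PMB removal (37 to 36 to 35), and O-acetylation of the C8 aldehyde enolate (35 to 33). The enol acetate is made before the C9 aldehyde exists, so only one aldehyde is present at a time. The ketene acetal is made last because it is the least stable function. The forward steps must give the Z enol acetate and must silylate the lactone at C11 without disturbing the enal.

**C6–C7 aldol, oxirane and lactone.** Aldehyde 33 comes from imide 31 by reductive removal of the auxiliary (via alcohol 32). In 31 the lactone C12–O bond, the C4–C5 oxirane and the C6–C7 bond are cut in turn (31 to 30 to 29), arriving at imide 27 and enal 17. The C6 hydroxyl of 29 does three jobs: it is the centre set by the auxiliary, it directs the epoxidation to the threo epoxy alcohol, and it then becomes the lactone oxygen. Adding a nucleophile to a preformed epoxy aldehyde would favour the erythro relation. The cut gives two fragments of similar size. The aldol must tolerate a Z enal with an allylic oxirane, and the lactonization must be mild.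

**Four-carbon fragment.** Imide 27 is cut at the N-acyl bond to acid 24 and auxiliary 25. Acid 24 comes from racemic lactone 21, whose lactone carbonyl marks the carboxyl that becomes C8 and whose ring oxygen becomes the C13 oxygen. Lactone 21 comes from dimethyl itaconate 18 by formal anti-Markovnikov hydration. Selective hydrolysis of a 2-substituted succinate diester would be less reliable. The C11 centre is not controlled because it is erased in 38.

**C1(10) alkene.** Enal 17 is simplified through 16, 15 and 13 to enoate 12, and the C10=C1 bond is cut to epoxy aldehyde 8 and phosphonate 11. The normal E-selective olefination places the ester trans to the oxirane; that carbon becomes C14 (reduced, then acylated with acid 14), while the PMB-oxymethyl arm cis to C2 becomes C9. A Z-selective olefination with the ester as C9 would require an ester reduction after the lactone is in place. The reduction with i-Bu2AlH is the reason this fragment is finished before the lactone is built.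

**C2–C3 oxirane and diene.** Epoxy aldehyde 8 comes from epoxy alcohol 7, and 7 from dienol 6 by asymmetric epoxidation; this is the only stage at which C2=C3 has a directing hydroxyl (on C1). The C3–C4 bond of 6 is cut to Z-iodide 4 and stannane 5, a coupling that keeps both alkene geometries. Iodide 4 comes from but-2-yn-1-ol 1 through 3, where trans-hydroalumination fixes the later cis relation of C3 and C6.

## Roads not taken

Alternative 1: The cut is the lactone C6–O bond. DDQ would remove hydride from the doubly allylic C6 of ring-opened acid A2, and the C12 carboxyl would capture the cation to give triene lactone A1, which already carries all four esters.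
- Merits: the lactone closes in one oxidation, no Lewis acid ever meets an oxirane, and the fragile diepoxide is postponed to the end. In these respects this road is better than the chosen one.
- Weak points: A1 has none of the centres C2–C6. C6 would form from a planar pentadienyl-type cation with only remote centres to bias it. Both oxiranes would have to be placed last on a conjugated triene inside the ring, with regio- and face control and without touching C1(10), the senecioate or the epoxy ester. DDQ could also abstract hydride at C9 or C14. The ten-membered Z,E,Z-triene A2 is itself an unsolved ring problem.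
- Comparison: the chosen plan sets all five centres C2–C6 on acyclic intermediates by catalyst, auxiliary or hydroxyl direction before the ring exists, and accepts one Lewis acid step on the diepoxide in return.

Alternative 2: The cut is the C2–C3 bond together with the C2–O bond of the oxirane. Base would turn sulfonium salt A4 (tetrahydrothiophenium at C2, aldehyde at C3) into an allylic ylide that adds to the aldehyde and closes both the ten-membered ring and the trans oxirane, giving A3.
- Merits: one step forms a C–C bond, the ring, an oxirane and two centres, as much as the chosen key step. No Lewis acid is needed, and the enol acetate geometry problem does not arise.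
- Weak points: the base meets the butenolide C6–H, and a furanolate would open the C4–C5 oxirane. The allylic ylide can react at its gamma terminus or rearrange by a 2,3-shift. The C3 aldehyde sits on a fully substituted oxirane carbon. The absolute sense at C2/C3 would rest on macrocyclic substrate control unless a chiral sulfide is built in. A3 still needs the PMB and silyl ethers exchanged for two esters.
- Comparison: the chosen plan sets C2/C3 early by a catalytic asymmetric epoxidation of predictable sense and pairs a neutral nucleophile with an aldehyde under non-basic conditions. It pays with the need to control the enol acetate geometry.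

Alternative 3: The cut is the C2=C3 double bond of a diene, seen as the result of breaking a C3–C8 bond. The C8 alkoxide of decalin mesylate A6 would fragment (Grob) to the ten-membered dienyl ketone A5.
- Merits: the medium ring arises from six-membered rings, so there is no entropic penalty and no high dilution. The alkene geometry follows stereospecifically from the anti-periplanar arrangement. Here this road is clearly superior to any direct ten-membered ring closure.
- Weak points: A5 is far from 44. C2=C3 must then be epoxidized from the correct face next to C1(10) without a directing group. The C8 ketone must be reduced selectively and acetylated. Three ethers must be exchanged for esters. A6 is a bicycle with a fused oxirane, a butenolide, a tertiary alcohol and several centres of its own that are destroyed again. The alkoxide may attack the butenolide or trigger other cleavages.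
- Comparison: the chosen plan closes the ring from an acyclic precursor in which every centre survives into 44, and the ring closure itself delivers the C8/C9 oxygen pattern. It has to set high dilution and a Lewis acid step against the easier ring formation of the fragmentation.

Key step: step 23

Remark: C13 is carried as its tert-butyldimethylsilyl ether from 24 to 42, because an acetate there would be an allylic leaving group on ketene acetal 38; the acetate goes on last.
Remark: the C11 centre is racemic in 21 and is carried as an epimeric mixture (drawn without configuration) from 27 to 37; it becomes sp2 in 38.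
Remark: ester 40 is taken as a commercial, enantiopure material.

## Steps

Step 1
Reactants: 1 but-2-yn-1-ol
Product: 3 (Z)-3-iodobut-2-en-1-ol, via cyclic alkenylaluminate 2 (not isolated)
Conditions: NaAlH2(OCH2CH2OMe)2, THF, 0 → 23 °C; then I2, −78 → 0 °C
Reagents that add atoms: iodine, II
Why: Alkoxide-directed trans-hydroalumination places aluminium on the distal alkyne carbon in a five-membered aluminate, and iodinolysis with retention gives the Z vinyl iodide (iodine cis to the carbinol carbon). This fixes the later cis relation of C3 and C6.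

Step 2
Reactants: 3 (Z)-3-iodobut-2-en-1-ol
Product: 4 tert-butyl{[(Z)-3-iodobut-2-en-1-yl]oxy}dimethylsilane
Conditions: TBSCl, imidazole, CH2Cl2, 0 → 23 °C
Reagents that add atoms: tert-butyldimethylsilyl chloride, CC(C)(C)[Si](C)(C)Cl
Why: Standard silylation of a primary alcohol; the group masks C6–OH until the C9/C14 unit is complete.

Step 3
Reactants: 4 silyl ether of 3; 5 (E)-3-(tributylstannyl)prop-2-en-1-ol
Product: 6 (2E,4Z)-6-(tert-butyldimethylsilyloxy)-4-methylhexa-2,4-dien-1-ol
Conditions: PdCl2(MeCN)2 (5 mol %), DMF, 23 °C
Reagents that add atoms: none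
Why: Stille coupling proceeds with retention at both alkenyl partners and forms the C3–C4 bond of the 2E,4Z diene; the free hydroxyl of 5 is tolerated.

Step 4
Reactants: 6 (2E,4Z)-dienol
Product: 7 [(2R,3R)-3-[(Z)-4-(tert-butyldimethylsilyloxy)but-2-en-2-yl]oxiran-2-yl]methanol
Conditions: Ti(OiPr)4 (10 mol %), D-(−)-diethyl tartrate (12 mol %), t-BuOOH, 4 Å molecular sieves, CH2Cl2, −20 °C
Reagents that add atoms: tert-butyl hydroperoxide, CC(C)(C)OO
Why: Sharpless asymmetric epoxidation oxidizes only the alkene of the free allylic alcohol. The D-(−)-tartrate gives the (2R,3R) epoxy alcohol, the mirror image of the (2S,3S) products obtained from E-allylic alcohols with the L-(+) ester, and so sets C2 and C3.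

Step 5
Reactants: 7 epoxy alcohol
Product: 8 (2S,3R)-3-[(Z)-4-(tert-butyldimethylsilyloxy)but-2-en-2-yl]oxirane-2-carbaldehyde
Conditions: Dess–Martin periodinane, pyridine, CH2Cl2, 0 °C
Reagents that add atoms: none
Why: Buffered Dess–Martin oxidation of a 2,3-epoxy alcohol gives the epoxy aldehyde without opening the oxirane; the descriptor at C2 changes only through the priority rules.

Step 6
Reactants: 9 trimethyl 2-phosphonoacrylate; 10 4-methoxybenzyl alcohol
Product: 11 methyl 2-(dimethoxyphosphoryl)-3-[(4-methoxybenzyl)oxy]propanoate
Conditions: KOt-Bu (5 mol %), THF, 0 → 23 °C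
Reagents that add atoms: none
Why: Alkoxide-catalysed oxa-Michael addition to the doubly activated acrylate gives the alpha-substituted phosphonoacetate in one step.

Step 7
Reactants: 8 epoxy aldehyde; 11 phosphonate
Product: 12 methyl (E)-2-{[(4-methoxybenzyl)oxy]methyl}-3-{(2R,3R)-3-[(Z)-4-(tert-butyldimethylsilyloxy)but-2-en-2-yl]oxiran-2-yl}prop-2-enoate
Conditions: LiCl, DBU, MeCN, 0 → 23 °C
Reagents that add atoms: none
Why: Horner–Wadsworth–Emmons olefination under Masamune–Roush conditions is mild enough for an epoxy aldehyde. The usual preference places the ester trans to the oxirane, so the ester carbon becomes C14 and the PMB-oxymethyl arm (future C9) is cis to C2.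

Step 8
Reactants: 12 enoate
Product: 13 (Z)-2-{[(4-methoxybenzyl)oxy]methyl}-3-{(2R,3R)-3-[(Z)-4-(tert-butyldimethylsilyloxy)but-2-en-2-yl]oxiran-2-yl}prop-2-en-1-ol
Conditions: i-Bu2AlH, CH2Cl2, −78 °C; aqueous sodium potassium tartrate
Reagents that add atoms: none
Why: 1,2-Reduction of the enoate to the allylic alcohol at −78 °C is faster than attack on the allylic oxirane; this is the only strong hydride step and precedes all lactone chemistry.

Step 9
Reactants: 13 allylic alcohol; 14 3-methylbut-2-enoic acid
Product: 15 (E)-2-{[(4-methoxybenzyl)oxy]methyl}-3-{(2R,3R)-3-[(Z)-4-(tert-butyldimethylsilyloxy)but-2-en-2-yl]oxiran-2-yl}prop-2-en-1-yl 3-methylbut-2-enoate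
Conditions: EDC·HCl, DMAP, CH2Cl2, 0 → 23 °C
Reagents that add atoms: none
Why: Steglich-type esterification of a primary allylic alcohol installs the C14 ester under neutral conditions.

Step 10
Reactants: 15 silyl ether
Product: 16 (E)-3-{(2R,3R)-3-[(Z)-4-hydroxybut-2-en-2-yl]oxiran-2-yl}-2-{[(4-methoxybenzyl)oxy]methyl}prop-2-en-1-yl 3-methylbut-2-enoate
Conditions: n-Bu4NF, AcOH, THF, 0 °C
Reagents that add atoms: none
Why: Buffered fluoride removes the primary silyl ether without touching the ester, the PMB ether or the oxirane.

Step 11
Reactants: 16 allylic alcohol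
Product: 17 (E)-2-{[(4-methoxybenzyl)oxy]methyl}-3-{(2R,3R)-3-[(Z)-4-oxobut-2-en-2-yl]oxiran-2-yl}prop-2-en-1-yl 3-methylbut-2-enoate
Conditions: Dess–Martin periodinane, pyridine, CH2Cl2, 0 °C
Reagents that add atoms: none
Why: Dess–Martin oxidation of a Z allylic alcohol gives the Z enal (C6 aldehyde) without isomerization when buffered; the product is used at once.

Step 12
Reactants: 18 dimethyl itaconate
Product: 21 methyl 5-oxotetrahydrofuran-3-carboxylate (racemic), via boronate 19 (not isolated), via hydroxy diester 20 (not isolated)
Conditions: B2pin2, CuCl (3 mol %), Xantphos (3 mol %), NaOt-Bu (9 mol %), MeOH, THF, 23 °C; then NaBO3·4H2O, THF/H2O; then TsOH·H2O (cat.), PhMe, 60 °C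
Reagents that add atoms: sodium perborate, [Na+].[O-]OB=O
Why: Copper-catalysed conjugate borylation puts boron on the methylene carbon, perborate oxidizes the C–B bond, and the gamma-hydroxy ester lactonizes. The lactone carbonyl thereby marks the carboxyl group that becomes C8.

Step 13
Reactants: 21 lactone ester
Product: 24 3-[(tert-butyldimethylsilyloxy)methyl]-4-methoxy-4-oxobutanoic acid (racemic), via sodium hydroxy carboxylate 22 (not isolated), via bis-silyl derivative 23 (not isolated)
Conditions: NaOH (1.0 equiv), THF/H2O, 0 °C; evaporation; TBSCl, imidazole, DMF, 23 °C; then THF/H2O/AcOH, 0 °C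
Reagents that add atoms: sodium hydroxide, [Na+].[OH-]; tert-butyldimethylsilyl chloride, CC(C)(C)[Si](C)(C)Cl
Why: Hydroxide opens the gamma-lactone faster than it attacks the alpha-branched methyl ester. Silylation of the salt gives silyl ether and silyl ester, and only the silyl ester is hydrolysed by aqueous acetic acid.

Step 14
Reactants: 24 acid; 25 (R)-4-benzyl-1,3-oxazolidin-2-one
Product: 27 methyl 4-[(R)-4-benzyl-2-oxo-1,3-oxazolidin-3-yl]-2-[(tert-butyldimethylsilyloxy)methyl]-4-oxobutanoate (C11 epimers), via mixed pivalic anhydride 26 (not isolated)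
Conditions: t-BuCOCl, Et3N, THF, −20 °C; then 25, LiCl, −20 → 23 °C
Reagents that add atoms: none
Why: N-Acylation of the oxazolidinone through the mixed pivalic anhydride with LiCl/Et3N avoids strong base and leaves the beta-silyloxy ester intact.

Step 15
Reactants: 27 imide; 17 enal
Product: 29 syn aldol adduct (6S,7R), via boron enolate 28 (not isolated)
Conditions: n-Bu2BOTf, i-Pr2NEt, CH2Cl2, −78 → 0 °C; then 17, −78 → −20 °C; pH 7 buffer, MeOH, H2O2, 0 °C
Reagents that add atoms: none
Why: Evans syn aldol reaction: the Z boron enolate of the imide (not of the less acidic ester) reacts through a chair transition state on the face away from the benzyl group. With the (R)-auxiliary this gives the (6S,7R) adduct, which has the C6 configuration of 44 (the descriptor changes later). A slight deficit of boron triflate leaves no free Lewis acid for the allylic oxirane.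

Step 16
Reactants: 29 aldol adduct
Product: 31 lactone imide (2R,3S,4S,5S,6R,7R), via epoxy alcohol 30 (not isolated)
Conditions: mCPBA, CH2Cl2, −20 → 0 °C; then DBU (0.2 equiv), 23 °C
Reagents that add atoms: 3-chloroperoxybenzoic acid, OOC(=O)c1cccc(Cl)c1
Why: Hydroxyl-directed peracid epoxidation: A(1,3) strain in the Z-trisubstituted allylic alcohol fixes the reactive conformer and oxygen is delivered syn to the hydroxyl, giving the threo epoxy alcohol (4S,5S). The C1(10) alkene, flanked by two allylic oxygens, and the senecioate react far more slowly. DBU then closes the gamma-lactone with loss of methanol.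

Step 17
Reactants: 31 lactone imide
Product: 32 lactone alcohol (C8 hydroxymethyl at C7)
Conditions: NaBH4, THF/H2O (4:1), 0 °C
Reagents that add atoms: none
Why: Borohydride in wet THF reduces the activated exocyclic imide carbonyl to the primary alcohol and releases the auxiliary; the lactone, the esters and the oxiranes react much more slowly at 0 °C.

Step 18
Reactants: 32 lactone alcohol
Product: 33 lactone aldehyde (C8 formyl at C7)
Conditions: Dess–Martin periodinane, pyridine, CH2Cl2, 0 °C
Reagents that add atoms: none
Why: Dess–Martin oxidation of the primary alcohol; the configuration at C7 is of no consequence because C7 becomes sp2 in the next step.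

Step 19
Reactants: 33 lactone aldehyde
Product: 35 Z enol acetate lactone, via lithium enolate 34 (not isolated)
Conditions: LiN(SiMe3)2 (1.0 equiv), THF, −78 °C; then Ac2O, −78 °C
Reagents that add atoms: acetic anhydride, CC(=O)OC(C)=O
Why: Kinetic deprotonation at C7, the most acidic C–H, gives the aldehyde enolate, which is O-acetylated. Lithium held between the enolate oxygen and the oxygens on the C6 side (ring oxygen, C4–C5 oxirane) should favour the Z isomer with acetoxy cis to C6. The ring C6–O bond lies in the nodal plane of the exocyclic enolate, so beta-elimination is stereoelectronically disfavoured.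

Step 20
Reactants: 35 enol acetate lactone
Product: 36 C9 allylic alcohol
Conditions: DDQ, CH2Cl2/pH 7 buffer (10:1), 0 → 23 °C
Reagents that add atoms: none
Why: Oxidative cleavage of the PMB ether by DDQ is neutral and leaves oxiranes, esters, the silyl ether and the enol acetate untouched.

Step 21
Reactants: 36 C9 allylic alcohol
Product: 37 C9 enal (formyl cis to C2)
Conditions: Dess–Martin periodinane, pyridine, CH2Cl2, 0 °C
Reagents that add atoms: none
Why: Buffered Dess–Martin oxidation gives the enal with retention of the alkene geometry; the aldehyde is made only now so that it meets no nucleophile before the ring closure.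

Step 22
Reactants: 37 enal lactone
Product: 38 ketene silyl acetal (C12 tert-butyldimethylsilyloxy; C11=C12 and Z C7=C8 enol acetate)
Conditions: TBSOTf, Et3N, CH2Cl2, −78 → −40 °C; pentane, filtration under argon
Reagents that add atoms: tert-butyldimethylsilyl trifluoromethanesulfonate, CC(C)(C)[Si](C)(C)OS(=O)(=O)C(F)(F)F
Why: Soft enolization: O-silylation of the lactone carbonyl and deprotonation at the allylic C11–H by the amine gives the silyl dienolate, as in the formation of silyloxyfurans from butenolides. Excess amine keeps free silyl triflate low so that the non-enolizable enal is not activated. The crude product is used directly.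

Step 23
Reactants: 38 ketene silyl acetal
Product: 39 macrocyclic C9 alcohol (2R,3S,4S,5S,6R,8R,9R) with C8 acetate and C13 silyl ether
Conditions: MgBr2·OEt2 (3 equiv), CH2Cl2, −78 → −30 °C, slow addition of 38 to a final 1 mM; pH 7 buffer
Reagents that add atoms: none
Why: Intramolecular vinylogous Mukaiyama aldol reaction: MgBr2 binds the enal oxygen, the silyl dienolate attacks through its terminal carbon C8, and loss of the silyl group from the silyloxycarbenium ion regenerates the conjugated C7=C11 butenolide. The closest known reaction type is the Lewis acid-promoted gamma-selective addition of silyl dienolates (silyloxyfurans and related ketene acetals) to aldehydes, including ring-closing versions. The ten-membered carbocycle closes in a 10-(enolendo)-exo-trig mode. C8 is controlled by the Z enol acetate together with C6: the C5 substituent of C6 holds the tether on one face of the planar dienolate, so C9 is delivered to that face, which gives 8R. C9 is controlled by the restricted tether (cis C1(10) alkene, two oxiranes) and by a transition state in which magnesium bridges the aldehyde oxygen and the C8 acetate; this places the two oxygens syn and corresponds to the threo (8R,9R) alcohol. Gamma attack is needed rather than alpha attack at C11: C11 is fully substituted and would become a quaternary centre, and Lewis acid-mediated silyl dienolate additions are gamma-selective. The C13 silyl ether, unlike an acetate, should not ionize from the ketene acetal, and the low temperature is chosen to spare the oxiranes.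

Step 24
Reactants: 40 methyl (S)-2-methyloxirane-2-carboxylate
Product: 41 (S)-2-methyloxirane-2-carboxylic acid
Conditions: LiOH, THF/H2O, 0 °C; then aq. HCl to pH 3, 0 °C, extraction
Reagents that add atoms: lithium hydroxide, [Li+].[OH-]
Why: Saponification of the glycidic ester at 0 °C leaves the quaternary centre and the oxirane intact; the acid is used without storage.

Step 25
Reactants: 39 macrocyclic alcohol; 41 epoxy acid
Product: 42 C9 (S)-2-methyloxirane-2-carboxylate with C13 silyl ether
Conditions: 2-methyl-6-nitrobenzoic anhydride, DMAP, Et3N, CH2Cl2, 23 °C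
Reagents that add atoms: none
Why: Shiina esterification through a mixed aromatic anhydride acylates hindered secondary alcohols with alpha-quaternary acids under mild conditions; C9–OH is the only free hydroxyl, so no selectivity is required.

Step 26
Reactants: 42 silyl ether
Product: 43 C13 alcohol
Conditions: Et3N·3HF, THF, 23 °C
Reagents that add atoms: none
Why: Nearly neutral fluoride cleaves the primary silyl ether while esters and oxiranes survive.

Step 27
Reactants: 43 C13 alcohol
Product: 44 target compound CNP0279449.1
Conditions: Ac2O, pyridine, DMAP (cat.), CH2Cl2, 0 °C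
Reagents that add atoms: acetic anhydride, CC(=O)OC(C)=O
Why: Acetylation of the single primary hydroxyl completes the ester pattern; no stereocentre is touched.

## Compound list

1 | but-2-yn-1-ol | CC#CCO | starting material
2 | sodium bis(2-methoxyethoxy) cyclic alkenylaluminate (3-methyl-2,5-dihydro-1,2-oxaaluminole ate complex) | CC1=CCO[Al-]1(OCCOC)OCCOC.[Na+] | intermediate
3 | (Z)-3-iodobut-2-en-1-ol | C/C(I)=C/CO | intermediate
4 | tert-butyl{[(Z)-3-iodobut-2-en-1-yl]oxy}dimethylsilane | C/C(I)=C/CO[Si](C)(C)C(C)(C)C | intermediate
5 | (E)-3-(tributylstannyl)prop-2-en-1-ol | OC/C=C/[Sn](CCCC)(CCCC)CCCC | starting material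
6 | (2E,4Z)-6-(tert-butyldimethylsilyloxy)-4-methylhexa-2,4-dien-1-ol | OC/C=C/C(C)=C\CO[Si](C)(C)C(C)(C)C | intermediate
7 | [(2R,3R)-3-[(Z)-4-(tert-butyldimethylsilyloxy)but-2-en-2-yl]oxiran-2-yl]methanol | OC[C@H]1O[C@@H]1/C(C)=C\CO[Si](C)(C)C(C)(C)C | intermediate
8 | (2S,3R)-3-[(Z)-4-(tert-butyldimethylsilyloxy)but-2-en-2-yl]oxirane-2-carbaldehyde | O=C[C@H]1O[C@@H]1/C(C)=C\CO[Si](C)(C)C(C)(C)C | intermediate
9 | trimethyl 2-phosphonoacrylate | C=C(C(=O)OC)P(=O)(OC)OC | starting material
10 | 4-methoxybenzyl alcohol | COc1ccc(CO)cc1 | starting material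
11 | methyl 2-(dimethoxyphosphoryl)-3-[(4-methoxybenzyl)oxy]propanoate (racemic) | COC(=O)C(COCc1ccc(OC)cc1)P(=O)(OC)OC | intermediate
12 | methyl (E)-2-{[(4-methoxybenzyl)oxy]methyl}-3-{(2R,3R)-3-[(Z)-4-(tert-butyldimethylsilyloxy)but-2-en-2-yl]oxiran-2-yl}prop-2-enoate | COc1ccc(COC/C(C(=O)OC)=C\[C@H]2O[C@@H]2/C(C)=C\CO[Si](C)(C)C(C)(C)C)cc1 | intermediate
13 | (Z)-2-{[(4-methoxybenzyl)oxy]methyl}-3-{(2R,3R)-3-[(Z)-4-(tert-butyldimethylsilyloxy)but-2-en-2-yl]oxiran-2-yl}prop-2-en-1-ol | COc1ccc(COC/C(CO)=C\[C@H]2O[C@@H]2/C(C)=C\CO[Si](C)(C)C(C)(C)C)cc1 | intermediate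
14 | 3-methylbut-2-enoic acid | CC(C)=CC(=O)O | starting material
15 | (E)-2-{[(4-methoxybenzyl)oxy]methyl}-3-{(2R,3R)-3-[(Z)-4-(tert-butyldimethylsilyloxy)but-2-en-2-yl]oxiran-2-yl}prop-2-en-1-yl 3-methylbut-2-enoate | COc1ccc(COC/C(COC(=O)C=C(C)C)=C\[C@H]2O[C@@H]2/C(C)=C\CO[Si](C)(C)C(C)(C)C)cc1 | intermediate
16 | (E)-3-{(2R,3R)-3-[(Z)-4-hydroxybut-2-en-2-yl]oxiran-2-yl}-2-{[(4-methoxybenzyl)oxy]methyl}prop-2-en-1-yl 3-methylbut-2-enoate | COc1ccc(COC/C(COC(=O)C=C(C)C)=C\[C@H]2O[C@@H]2/C(C)=C\CO)cc1 | intermediate
17 | (E)-2-{[(4-methoxybenzyl)oxy]methyl}-3-{(2R,3R)-3-[(Z)-4-oxobut-2-en-2-yl]oxiran-2-yl}prop-2-en-1-yl 3-methylbut-2-enoate (C6 aldehyde; C9 PMB ether; C14 senecioate) | COc1ccc(COC/C(COC(=O)C=C(C)C)=C\[C@H]2O[C@@H]2/C(C)=C\C=O)cc1 | intermediate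
18 | dimethyl itaconate | C=C(CC(=O)OC)C(=O)OC | starting material
19 | dimethyl 2-[(4,4,5,5-tetramethyl-1,3,2-dioxaborolan-2-yl)methyl]succinate (racemic) | COC(=O)CC(CB1OC(C)(C)C(C)(C)O1)C(=O)OC | intermediate
20 | dimethyl 2-(hydroxymethyl)succinate (racemic) | COC(=O)CC(CO)C(=O)OC | intermediate
21 | methyl 5-oxotetrahydrofuran-3-carboxylate (racemic) | COC(=O)C1COC(=O)C1 | intermediate
22 | sodium 3-(hydroxymethyl)-4-methoxy-4-oxobutanoate (racemic) | COC(=O)C(CO)CC(=O)[O-].[Na+] | intermediate
23 | tert-butyldimethylsilyl 3-[(tert-butyldimethylsilyloxy)methyl]-4-methoxy-4-oxobutanoate (racemic) | COC(=O)C(CO[Si](C)(C)C(C)(C)C)CC(=O)O[Si](C)(C)C(C)(C)C | intermediate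
24 | 3-[(tert-butyldimethylsilyloxy)methyl]-4-methoxy-4-oxobutanoic acid (racemic) | COC(=O)C(CO[Si](C)(C)C(C)(C)C)CC(=O)O | intermediate
25 | (R)-4-benzyl-1,3-oxazolidin-2-one | O=C1N[C@H](Cc2ccccc2)CO1 | starting material
26 | mixed anhydride of 24 with pivalic acid (racemic) | COC(=O)C(CO[Si](C)(C)C(C)(C)C)CC(=O)OC(=O)C(C)(C)C | intermediate
27 | methyl 4-[(R)-4-benzyl-2-oxo-1,3-oxazolidin-3-yl]-2-[(tert-butyldimethylsilyloxy)methyl]-4-oxobutanoate (C11 epimers) | COC(=O)C(CO[Si](C)(C)C(C)(C)C)CC(=O)N1C(=O)OC[C@H]1Cc1ccccc1 | intermediate
28 | dibutylboron (Z)-enolate of 27 (C11 epimers) | COC(=O)C(CO[Si](C)(C)C(C)(C)C)/C=C(\OB(CCCC)CCCC)N1C(=O)OC[C@H]1Cc1ccccc1 | intermediate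
29 | syn aldol adduct: (6S,7R)-6-hydroxy compound, C7 bearing the N-acyl (R)-4-benzyloxazolidinone carbonyl (C8) and the CH(CH2OTBS)CO2Me unit (C11–C13); (2R,3R) oxirane, 4Z alkene, C9 PMB ether, C14 senecioate; C11 epimers | COc1ccc(COC/C(COC(=O)C=C(C)C)=C\[C@H]2O[C@@H]2/C(C)=C\[C@H](O)[C@H](C(=O)N2C(=O)OC[C@H]2Cc2ccccc2)C(CO[Si](C)(C)C(C)(C)C)C(=O)OC)cc1 | intermediate
30 | threo epoxy alcohol (2R,3S,4S,5S,6R,7R) from 29; C11 epimers | COc1ccc(COC/C(COC(=O)C=C(C)C)=C\[C@H]2O[C@@H]2[C@@]2(C)O[C@H]2[C@H](O)[C@H](C(=O)N2C(=O)OC[C@H]2Cc2ccccc2)C(CO[Si](C)(C)C(C)(C)C)C(=O)OC)cc1 | intermediate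
31 | 12,6-lactone imide (2R,3S,4S,5S,6R,7R); C7 trans to C6 substituent, carrying the oxazolidinone carbonyl; C11 CH2OTBS; C11 epimers | COc1ccc(COC/C(COC(=O)C=C(C)C)=C\[C@H]2O[C@@H]2[C@@]2(C)O[C@H]2[C@@H]2OC(=O)C(CO[Si](C)(C)C(C)(C)C)[C@H]2C(=O)N2C(=O)OC[C@H]2Cc2ccccc2)cc1 | intermediate
32 | lactone alcohol (2R,3S,4S,5S,6R,7S) with C7 hydroxymethyl (C8); C11 epimers | COc1ccc(COC/C(COC(=O)C=C(C)C)=C\[C@H]2O[C@@H]2[C@@]2(C)O[C@H]2[C@@H]2OC(=O)C(CO[Si](C)(C)C(C)(C)C)[C@H]2CO)cc1 | intermediate
33 | lactone aldehyde (2R,3S,4S,5S,6R,7R) with C7 formyl (C8); C11 epimers | COc1ccc(COC/C(COC(=O)C=C(C)C)=C\[C@H]2O[C@@H]2[C@@]2(C)O[C@H]2[C@@H]2OC(=O)C(CO[Si](C)(C)C(C)(C)C)[C@H]2C=O)cc1 | intermediate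
34 | lithium (Z)-enolate of 33 (oxygen cis to C6); C11 epimers | COc1ccc(COC/C(COC(=O)C=C(C)C)=C\[C@H]2O[C@@H]2[C@@]2(C)O[C@H]2[C@@H]2OC(=O)C(CO[Si](C)(C)C(C)(C)C)/C2=C/[O-])cc1.[Li+] | intermediate
35 | Z enol acetate lactone (C7=C8, acetoxy cis to C6); 2R,3S,4S,5S,6R; C9 PMB ether; C11 epimers | COc1ccc(COC/C(COC(=O)C=C(C)C)=C\[C@H]2O[C@@H]2[C@@]2(C)O[C@H]2[C@@H]2OC(=O)C(CO[Si](C)(C)C(C)(C)C)/C2=C/OC(C)=O)cc1 | intermediate
36 | C9 allylic alcohol of 35 (hydroxymethyl cis to C2); C11 epimers | OC/C(COC(=O)C=C(C)C)=C\[C@H]2O[C@@H]2[C@@]2(C)O[C@H]2[C@@H]2OC(=O)C(CO[Si](C)(C)C(C)(C)C)/C2=C/OC(C)=O | intermediate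
37 | C9 enal (formyl cis to C2) with Z enol acetate lactone; C11 epimers | O=C/C(COC(=O)C=C(C)C)=C\[C@H]2O[C@@H]2[C@@]2(C)O[C@H]2[C@@H]2OC(=O)C(CO[Si](C)(C)C(C)(C)C)/C2=C/OC(C)=O | intermediate
38 | ketene silyl acetal: 2-(tert-butyldimethylsilyloxy)-4,5-dihydrofuran with C11 CH2OTBS, Z C7=C8 enol acetate, C9 enal; 2R,3S,4S,5S,6R | O=C/C(COC(=O)C=C(C)C)=C\[C@H]2O[C@@H]2[C@@]2(C)O[C@H]2[C@@H]2OC(O[Si](C)(C)C(C)(C)C)=C(CO[Si](C)(C)C(C)(C)C)/C2=C/OC(C)=O | intermediate
39 | macrocyclic C9 alcohol (2R,3S,4S,5S,6R,8R,9R): 44 with C9 hydroxyl and C13 tert-butyldimethylsilyl ether | CC(C)(C)[Si](C)(C)OCC1=C2[C@@H](OC(C)=O)[C@H](O)/C(COC(=O)C=C(C)C)=C\[C@H]3O[C@@H]3[C@@]3(C)O[C@H]3[C@@H]2OC1=O | intermediate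
40 | methyl (S)-2-methyloxirane-2-carboxylate | COC(=O)[C@]1(C)CO1 | starting material
41 | (S)-2-methyloxirane-2-carboxylic acid | OC(=O)[C@]1(C)CO1 | intermediate
42 | C9 (S)-2-methyloxirane-2-carboxylate with C13 tert-butyldimethylsilyl ether (2R,3S,4S,5S,6R,8R,9R) | CC(C)(C)[Si](C)(C)OCC1=C2[C@@H](OC(C)=O)[C@H](OC(=O)[C@]3(C)CO3)/C(COC(=O)C=C(C)C)=C\[C@H]3O[C@@H]3[C@@]3(C)O[C@H]3[C@@H]2OC1=O | intermediate
43 | C13 alcohol (44 lacking the C13 acetyl group) | OCC1=C2[C@@H](OC(C)=O)[C@H](OC(=O)[C@]3(C)CO3)/C(COC(=O)C=C(C)C)=C\[C@H]3O[C@@H]3[C@@]3(C)O[C@H]3[C@@H]2OC1=O | intermediate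
44 | CNP0279449.1 (2R,3S,4S,5S,6R,8R,9R; side-chain oxirane 2S) | CC(=O)OCC1=C2[C@@H](OC(C)=O)[C@H](OC(=O)[C@]3(C)CO3)/C(COC(=O)C=C(C)C)=C\[C@H]3O[C@@H]3[C@@]3(C)O[C@H]3[C@@H]2OC1=O | target

## Step count and risk

Total step count: 27. Longest linear sequence: 22 steps (steps 1–5, 7–11, 15–23 and 25–27, from 1). Side branches: step 6 (phosphonate), steps 12–14 (imide), step 24 (epoxy acid).

Least certain steps:

**Step 23 (key step).** The most likely failure is poor facial selectivity at the C9 aldehyde in a flexible ten-membered transition state. Competing processes are bromide or Lewis acid opening of the allylic C2–C3 oxirane, Z-to-E isomerization of the enal, and oligomerization. Fallback for the stereochemical failure, setting out from 38 and returning at 39: the cyclization is run as described and the C9 epimer F1 is not discarded. Dess–Martin oxidation should give the C9 enone F2 without touching the C8 acetate. A reagent-controlled 1,2-reduction (oxazaborolidine-catalysed reduction with BH3·SMe2, catalyst enantiomer chosen for the 9R alcohol; NaBH4/CeCl3 if the ring itself directs correctly) then gives 39. This replaces substrate control in the C–C bond formation by reagent control in a reduction.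

**Step 22.** The silyl triflate may activate the enal before the dienolate is trapped, leading to premature, uncontrolled cyclization or to amine addition with loss of alkene geometry; the ketene acetal may also be hydrolysed on handling. Fallback, setting out from 37 and returning at 44: enol silane formation and Mukaiyama cyclization are run in one pot with TBSOTf/i-Pr2NEt at high dilution, the silyl triflate serving as silylating agent and as Lewis acid. This should give the C9,C13-bis(silyl ether) F3. Et3N·3HF then gives diol F4. Selective acetylation of the primary C13 hydroxyl (Ac2O, 2,4,6-collidine, −40 °C) gives C13 acetate F5. Esterification of F5 with 41 under the conditions of step 25 gives 44.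

**Step 19.** The enolate may be acetylated with loss of geometric control (E isomer, acetoxy cis to C11, which would lead to the C8 epimer), and excess base may move the double bond into conjugation with the lactone. Fallback, setting out from 33 and returning at 33: reliance on kinetic selectivity is replaced by a separation and recycling loop. The isomers are separated by chromatography, and the E isomer F6 is converted back to 33 by selective methanolysis of the enol ester (K2CO3, MeOH, −20 °C) and resubmitted.

**Step 17.** Under the basic borohydride conditions the new primary C8 hydroxyl may attack the lactone carbonyl, so that the acyl group migrates from O6 to O8 (translactonization); the lactone may also be over-reduced. Fallback, setting out from 31 and returning at 33: the imide is reduced directly to the aldehyde with Cp2Zr(H)Cl in THF at 23 °C, a reagent known to take tertiary amides and N-acyl oxazolidinones to aldehydes in the presence of esters. The alcohol stage is bypassed and no new isolated compound arises.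

**Step 7.** The alpha-branched phosphonate may give the trisubstituted alkene with eroded E selectivity, and the epoxy aldehyde is base-sensitive. Fallback, setting out from 8 and returning at 15: Knoevenagel condensation of 8 with dimethyl malonate (piperidinium acetate) gives alkylidene malonate F7, in which no alkene geometry exists. i-Bu2AlH at −78 °C gives diol F8. Acylation of the less hindered hydroxymethyl group, the one trans to the oxirane, with 14 (1 equiv, EDC·HCl, DMAP, −20 °C, or a lipase with the vinyl ester) gives mono-senecioate F9. Etherification of the remaining hydroxyl with 4-methoxybenzyl bromide and Ag2O gives 15. The geometry problem is thereby exchanged for a site-selectivity problem.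

## Further compounds

F1 | step 23 | C9 epimer of 39 (2R,3S,4S,5S,6R,8R,9S) | CC(C)(C)[Si](C)(C)OCC1=C2[C@@H](OC(C)=O)[C@@H](O)/C(COC(=O)C=C(C)C)=C\[C@H]3O[C@@H]3[C@@]3(C)O[C@H]3[C@@H]2OC1=O
F2 | step 23 | C9 ketone (enone) with C8 acetate and C13 silyl ether | CC(C)(C)[Si](C)(C)OCC1=C2[C@@H](OC(C)=O)C(=O)/C(COC(=O)C=C(C)C)=C\[C@H]3O[C@@H]3[C@@]3(C)O[C@H]3[C@@H]2OC1=O
F3 | step 22 | C9,C13-bis(tert-butyldimethylsilyl ether) of the macrocycle | CC(C)(C)[Si](C)(C)OCC1=C2[C@@H](OC(C)=O)[C@H](O[Si](C)(C)C(C)(C)C)/C(COC(=O)C=C(C)C)=C\[C@H]3O[C@@H]3[C@@]3(C)O[C@H]3[C@@H]2OC1=O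
F4 | step 22 | C9,C13 diol of the macrocycle | OCC1=C2[C@@H](OC(C)=O)[C@H](O)/C(COC(=O)C=C(C)C)=C\[C@H]3O[C@@H]3[C@@]3(C)O[C@H]3[C@@H]2OC1=O
F5 | step 22 | C13 acetate with free C9 hydroxyl (44 lacking the epoxy ester) | CC(=O)OCC1=C2[C@@H](OC(C)=O)[C@H](O)/C(COC(=O)C=C(C)C)=C\[C@H]3O[C@@H]3[C@@]3(C)O[C@H]3[C@@H]2OC1=O
F6 | step 19 | E enol acetate isomer of 35 (acetoxy cis to C11) | COc1ccc(COC/C(COC(=O)C=C(C)C)=C\[C@H]2O[C@@H]2[C@@]2(C)O[C@H]2[C@@H]2OC(=O)C(CO[Si](C)(C)C(C)(C)C)/C2=C\OC(C)=O)cc1
F0 | step 17 | none | none
F7 | step 7 | dimethyl 2-{[(2R,3R)-3-[(Z)-4-(tert-butyldimethylsilyloxy)but-2-en-2-yl]oxiran-2-yl]methylidene}malonate | COC(=O)C(C(=O)OC)=C[C@H]1O[C@@H]1/C(C)=C\CO[Si](C)(C)C(C)(C)C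
F8 | step 7 | 2-{[(2R,3R)-3-[(Z)-4-(tert-butyldimethylsilyloxy)but-2-en-2-yl]oxiran-2-yl]methylidene}propane-1,3-diol | OCC(CO)=C[C@H]1O[C@@H]1/C(C)=C\CO[Si](C)(C)C(C)(C)C
F9 | step 7 | mono-senecioate of F8 (ester arm trans to the oxirane; free hydroxymethyl cis) | OC/C(COC(=O)C=C(C)C)=C\[C@H]1O[C@@H]1/C(C)=C\CO[Si](C)(C)C(C)(C)C
A1 | alternative 1 | 1(10)Z,2E,4Z-triene lactone carrying all four esters | CC(=O)OCC1=C2[C@@H](OC(C)=O)[C@H](OC(=O)[C@]3(C)CO3)/C(COC(=O)C=C(C)C)=C\C=C\C(C)=C/[C@@H]2OC1=O
A2 | alternative 1 | ring-opened C12 acid with C6 methylene and exocyclic C7=C11 | CC(=O)OC/C(C(=O)O)=C1\[C@@H](OC(C)=O)[C@H](OC(=O)[C@]2(C)CO2)/C(COC(=O)C=C(C)C)=C\C=C\C(C)=C/C1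
A3 | alternative 2 | ten-membered diepoxide lactone with C9 PMB ether and C14 silyl ether | CC(=O)OCC1=C2[C@@H](OC(C)=O)[C@H](OCc4ccc(OC)cc4)/C(CO[Si](C)(C)C(C)(C)C)=C\[C@H]3O[C@@H]3[C@@]3(C)O[C@H]3[C@@H]2OC1=O
A4 | alternative 2 | C2 tetrahydrothiophenium salt (triflate) with C3 aldehyde on the C4–C5 oxirane | CC(=O)OCC1=C([C@@H](OC(C)=O)[C@H](OCc2ccc(OC)cc2)/C(CO[Si](C)(C)C(C)(C)C)=C\C[S+]2CCCC2)[C@@H](OC1=O)[C@@H]1O[C@]1(C)C=O.[O-]S(=O)(=O)C(F)(F)F
A5 | alternative 3 | ten-membered 1(10)Z,2E-dienyl C8 ketone with C4–C5 oxirane and butenolide | CC(C)(C)[Si](C)(C)OCC1=C2C(=O)[C@H](OCc5ccc(OC)cc5)/C(COCc5ccc(OC)cc5)=C\C=C\[C@@]3(C)O[C@H]3[C@@H]2OC1=O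
A6 | alternative 3 | trans-fused decalin (C3–C8 bond) with C8 tertiary alcohol and equatorial C2 mesylate | CC(C)(C)[Si](C)(C)OCC1=C2[C@@]4(O)[C@H](OCc5ccc(OC)cc5)/C(COCc5ccc(OC)cc5)=C\[C@@H](OS(C)(=O)=O)[C@@H]4[C@@]3(C)O[C@H]3[C@@H]2OC1=O
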